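Remark: abietane numbering is used throughout (ring A = C1–C5, C10; ring B = C5–C10; ring C = C8, C9, C11–C14; side chain C15–C17; C20 = lactone carbonyl). Ar = 5-[(2S)-1-(benzyloxy)propan-2-yl]-2-bromo-3,4-dimethoxyphenyl. The ligand enantiomer of step 3 that gives the (S) side chain is assumed to be identified in a trial run.

## Structural features

The target is 16-acetoxycarnosol. A gem-dimethylcyclohexane (ring A) and a catechol-bearing benzene (ring C) flank ring B, and the C20 carbonyl on C10 is tied through oxygen to C7, so that ring B, the lactone and the arene form a 2-oxabicyclo[2.2.2]octan-3-one with the arene as one bridge. Three stereocentres sit in this cage: the quaternary, benzylic C10 (R) is adjacent to C5 (S), and C7 (S) faces C10 across ring B through the lactone. The fourth, C15 (S), lies on the side chain of ring C, insulated from the others by the arene, and can only be set by an external reagent. The fragile groups are the C11/C12 catechol (oxidised by air and base), the C7–O bond (a para-oxygenated benzylic ester, open to ionisation and hydrogenolysis) and the primary C16 acetate (lost to organolithiums, amide bases and boron halides). The real difficulties are the fully substituted C10, wedged between ring A, the carbonyl and an arene carbon with an ortho oxygen, and the need to acylate one hydroxyl out of three. The key step exploits the fact that C10 is the α-carbon of the C20 lactone while C9 is an ortho carbon of the aryl group on C7: with the C7–O–C20 tether in place, C9 is held over the C10 enolate and ring B closes by forming the single C9–C10 bond. The trans A/B junction then follows from geometry, since only the enolate face that carries the aryl group can bond.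

## Logic of the disconnections

23 to 22: the acetyl C–O bond at O16 is cut. The acetate is the one group that cannot pass through the organolithium, amide-base and boron-halide steps, so it goes on last. The gain is that all three hydroxyls can be unmasked together. The demand is an acylation that picks the primary aliphatic hydroxyl over two phenols, which points to an enzymatic acyl transfer.

22 to 21: the two O–CH3 bonds at C11/C12 and the O–CH2Ph bond at C16 are cut. These ethers tolerate every earlier step and fall in one operation. The forward step must spare the C7–O bond and must not let the freed benzyl cation alkylate C14.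

21 to 19: the C9–C10 bond is cut. This removes the quaternary stereocentre, ring B and the bicyclic cage in one stroke and leaves a ring A-fused lactone whose only controlling centres are C7 and C5. The forward step needs a halogen on C9, an enolate at C10 and the aryl group on C7 trans to the C5–C4 bond; the C10 configuration of 19 is irrelevant.

19 to 17: the C1–C10 bond is cut, opening ring A to a 3-bromopropyl chain on C4. Ring A then comes from an acyclic five-carbon piece. The forward step is an enolate C-alkylation forming a six-membered ring that must leave the aryl bromide alone. A four-step ring A construction by conjugate allylation, enolate allylation, ring-closing metathesis and hydrogenation was set aside: Lewis-acid conjugate allylation of unsaturated lactones is unreliable, the Lewis acid endangers the C7–O bond, and the hydrogenation would have to spare C9–Br.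

17 to 15 and 16: the C4–C5 bond is cut. A quaternary carbon next to a stereocentre is best made by adding a tertiary radical to the unsaturated lactone. The cut separates the aryl lactone from a commercial alkene. The addition must occur anti to the C7 aryl group and tolerate both bromides.

15 to 14, then to 12 and 13: the C5=C10 double bond is cut as a metathesis retron, then the C20–O acyl bond. The lactone is reduced to a homoallylic alcohol with one stereocentre plus a two-carbon acyl unit. The forward metathesis involves an electron-poor acrylate.

12 to 10: the C6–C7 bond is cut. C7 arises from an aldehyde by reagent-controlled allylation, which must be highly face-selective, independent of the remote C15, and tolerant of the ortho bromide.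

10 to 7: the C9–Br bond is cut and the aldehyde is masked. C9 lies between the C8 substituent and the C11 oxygen; electrophilic bromination would go to C14, para to that oxygen. Directed metalation is therefore required, and it must be regioselective and spare the benzyl ether.

7 to 6, then to 4: the O–benzyl bond is cut, then the C16–O and C15–H bonds as a hydroboration retron. C15 arises from a prochiral 1,1-disubstituted alkene. The forward step needs catalyst-controlled face selection with anti-Markovnikov regiochemistry, with the aldehyde masked.

4 to 2 and 3, then to 1: the C13–C15 bond is cut as an sp2–sp2 coupling, then the acetal C–O bonds. Everything is then commercial. The acetal only has to survive aqueous base.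

## Other disconnections considered

Alternative 1: The cut runs through ring C at C9–C11 and C8–C14. The arene would be assembled last from the trans-decalin enone A2 (C7 ketone, C8=C9 alkene, ester on C10) and the enantiopure 2-silyloxy diene A3 that carries the C15 side chain; a Diels–Alder reaction under Brønsted-superacid catalysis would give the tricyclic silyl enol ether A1.
- In its favour: it is convergent and forms two C–C bonds and a ring at once. The quaternary C10 and its trans relation to C5 are secured in A2 by classical decalin chemistry and not by a strained ring closure; on this point it is the better plan.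
- Against it here: A1 has oxygen only at C12, so the C11 oxygen and the aromatic ring must still be made by dehydrogenation and ortho-oxidation. The C7 ketone must be reduced to the 7β-alcohol and lactonised. The two stereocentres formed in the cycloaddition (C8, C9) are destroyed on aromatisation. The β-carbon of A2 is neopentyl. The enol ether of A1 lies next to C15, so an acid-induced double-bond shift could erase the side-chain stereocentre.
- Comparison: structurally it builds ring C instead of ring B and postpones the lactone. Mechanistically it is an ionic cycloaddition without a transition metal. In step count it is behind, since several redox and deprotection steps follow A1 whereas two follow 21. On setting C15 early the two plans are equal.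

Alternative 2: The cuts are C4–C5 and C1–C10. An isopropenyl organolithium would add to C5 of the chiral 1-naphthyl oxazoline A5, and the anionic adduct would be alkylated at C10 by a homoallylic iodide from the opposite face, giving the trans-disubstituted dihydronaphthalene A4.
- In its favour: C5 and the quaternary C10 are set together, trans, under auxiliary control in an unstrained intermolecular step; on making C10 without a bridged metallacycle it is the better plan. Rings B and C come ready-made, and the C6=C7 styrene of A4 is well placed for acid-mediated lactonisation onto C7.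
- Against it here: the oxazoline sits peri to the C11 methoxy group and is twisted out of conjugation, which weakens the acceptor. Closing ring A between the butenyl and isopropenyl groups does not give the gem-dimethyl C4 directly; metathesis leaves a C3=C4 alkene with one methyl, and a further methylation sequence is needed. Hydrolysing an oxazoline on a neopentyl quaternary carbon is slow and usually takes several steps. A5 is a heavily substituted naphthalene that needs its own synthesis.
- Comparison: both plans install the C7 oxygen late and both rely on a tether or auxiliary for C10, so they are equal in stereochemical logic. In step economy the alternative is clearly longer after its key step.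

Alternative 3: The cuts are C5–C10 and C6–C7. Dehydration of the o-formyl arylacetic acid A7 with an acid anhydride on heating would give the transient 2-benzopyran-3-one A8, which adds the tethered vinyl group intramolecularly to give A6, the 3-silyloxy analogue of carnosol dimethyl ether 16-acetate.
- In its favour: it is the most bond-forming option, with rings A and B, two C–C bonds, three stereocentres and the lactone bridge all made at once and without metal. The acetate is already present, so no late selective acylation is needed; that is a real advantage over the chosen plan. The cis relation of C7–O and C20 is geometrically enforced, as in the chosen plan.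
- Against it here: the dienophile is an unactivated vinyl group on the quaternary C4. The trans A/B outcome rests on a remote C3 silyloxy group that must afterwards be removed by desilylation and radical deoxygenation. A8 is prone to dimerise. A7 is a penta-substituted arene with vicinal formyl and branched acetic acid groups. The final demethylation would have to be done with the acetate in place.
- Comparison: the alternative is equal or better in bonds formed per step. It is weaker in stereocontrol at C5, which the chosen plan fixes earlier by a substrate-controlled addition, and it is no shorter once the C3 deoxygenation is counted.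

Key step: step 11

## Route

Step 1
Reactants: 1 5-bromo-3,4-dimethoxybenzaldehyde
Product: 2 1-bromo-5-(dimethoxymethyl)-2,3-dimethoxybenzene
Conditions: HC(OMe)3, TsOH·H2O (2 mol %), MeOH, 25 °C; then Et3N
Reagents that add atoms: trimethyl orthoformate, COC(OC)OC
Why: Acid-catalysed acetalisation with the orthoformate as water scavenger is routine for electron-rich benzaldehydes; the acetal hides the carbonyl from the boron hydride of step 3 and later serves as ortho-director in step 5.

Step 2
Reactants: 2 1-bromo-5-(dimethoxymethyl)-2,3-dimethoxybenzene; 3 isopropenylboronic acid pinacol ester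
Product: 4 5-(dimethoxymethyl)-1,2-dimethoxy-3-(prop-1-en-2-yl)benzene
Conditions: PdCl2(dppf) (3 mol %), K2CO3, 1,4-dioxane/H2O (4:1), 85 °C
Reagents that add atoms: none
Why: Suzuki–Miyaura coupling of an aryl bromide with an alkenyl boronate; the acetal is stable to aqueous carbonate and one ortho methoxy group does not hinder oxidative addition.

Step 3
Reactants: 4 5-(dimethoxymethyl)-1,2-dimethoxy-3-(prop-1-en-2-yl)benzene
Product: 6 (2S)-2-[5-(dimethoxymethyl)-2,3-dimethoxyphenyl]propan-1-ol, via pinacol boronate 5 (not isolated)
Conditions: HBpin, CoCl2·L* (2 mol %; L* = enantiopure 2-(4-tert-butyl-4,5-dihydrooxazol-2-yl)-6-[1-(2,6-diisopropylphenylimino)ethyl]pyridine), NaBHEt3 (4 mol %), THF, 25 °C; then NaOH, H2O2, 0 °C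
Reagents that add atoms: pinacolborane, CC1(C)OBOC1(C)C (its boron stays only in 5); hydrogen peroxide, OO
Why: Cobalt-catalysed asymmetric anti-Markovnikov hydroboration of 1,1-disubstituted aryl alkenes is an established route to 2-arylpropyl boronates. C15 is set by the chiral ligand in the face-selective insertion of the alkene, and stereoretentive oxidation turns (R)-5 into (S)-6 (the descriptor changes only through CIP priorities).

Step 4
Reactants: 6 (2S)-2-[5-(dimethoxymethyl)-2,3-dimethoxyphenyl]propan-1-ol
Product: 7 1-[(2S)-1-(benzyloxy)propan-2-yl]-5-(dimethoxymethyl)-2,3-dimethoxybenzene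
Conditions: NaH, BnBr, n-Bu4NI (cat.), THF, 0 → 25 °C
Reagents that add atoms: benzyl bromide, BrCc1ccccc1
Why: Williamson etherification of a primary alkoxide; the benzyl ether withstands the later bases and is removed with the methyl ethers in step 12.

Step 5
Reactants: 7 1-[(2S)-1-(benzyloxy)propan-2-yl]-5-(dimethoxymethyl)-2,3-dimethoxybenzene
Product: 10 5-[(2S)-1-(benzyloxy)propan-2-yl]-2-bromo-3,4-dimethoxybenzaldehyde, via aryllithium 8 (not isolated), via bromo acetal 9 (not isolated)
Conditions: n-BuLi, THF, −20 → 0 °C; BrCl2C–CCl2Br, −78 → 0 °C; then 1 M HCl, THF, 25 °C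
Reagents that add atoms: 1,2-dibromo-1,1,2,2-tetrachloroethane, BrC(Cl)(Cl)C(Cl)(Cl)Br; water, O
Why: Directed ortho-metalation: C9–H lies between the acetal and the C11 methoxy group and is removed through cooperative coordination, whereas C14–H has one director and an alkyl neighbour. The aryllithium takes electrophilic bromine from the dibromide and dilute acid releases the aldehyde. Electrophilic bromination is no substitute because it would attack C14, para to the C11 oxygen.

Step 6
Reactants: 10 5-[(2S)-1-(benzyloxy)propan-2-yl]-2-bromo-3,4-dimethoxybenzaldehyde
Product: 12 (1S)-1-Ar-but-3-en-1-ol, via borinate ester 11 (not isolated)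
Conditions: (−)-Ipc2B(allyl) (1 M in pentane), Et2O, −78 °C; then NaOH, H2O2, 0 → 25 °C
Reagents that add atoms: (−)-B-allyldiisopinocampheylborane, C=CCB([C@@H]1C[C@@H]2C[C@H]([C@H]1C)C2(C)C)[C@@H]1C[C@@H]2C[C@H]([C@H]1C)C2(C)C
Why: Brown allylboration through a closed chair transition state; the reagent derived from (+)-α-pinene delivers the allyl group to the Si face of aryl aldehydes and should give the (1S) alcohol regardless of the remote C15 centre. Oxidative work-up cleaves the borinate.

Step 7
Reactants: 12 (1S)-1-Ar-but-3-en-1-ol; 13 acryloyl chloride
Product: 14 (1S)-1-Ar-but-3-en-1-yl prop-2-enoate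
Conditions: Et3N, DMAP (5 mol %), CH2Cl2, −20 → 0 °C
Reagents that add atoms: none
Why: Acylation of a secondary benzylic alcohol by an acid chloride under nucleophilic catalysis; the low temperature limits conjugate addition of amine to the acrylate.

Step 8
Reactants: 14 (1S)-1-Ar-but-3-en-1-yl prop-2-enoate
Product: 15 (6S)-6-Ar-5,6-dihydro-2H-pyran-2-one
Conditions: second-generation Grubbs catalyst (5 mol %), CH2Cl2 (5 mM), 40 °C
Reagents that add atoms: none
Why: Ring-closing metathesis of an acrylate with a terminal alkene to a 5,6-dihydro-2H-pyran-2-one is standard with this ruthenium carbene; loss of ethene drives it and neither the bromide nor the ethers interfere.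

Step 9
Reactants: 15 (6S)-6-Ar-5,6-dihydro-2H-pyran-2-one; 16 5-bromo-2-methylpent-2-ene
Product: 17 (4R,6S)-6-Ar-4-(5-bromo-2-methylpentan-2-yl)oxan-2-one
Conditions: Fe(acac)3 (30 mol %), PhSiH3, EtOH/HOCH2CH2OH (5:1), 60 °C; 16 in excess
Reagents that add atoms: none
Why: Iron-catalysed reductive olefin coupling (metal-hydride hydrogen-atom transfer, then Giese addition): an iron hydride from Fe(acac)3 and PhSiH3 gives a hydrogen atom to C3 of 16, the tertiary C4 radical adds to C5 of the unsaturated lactone, and the C10 radical is reduced and protonated by ethanol. C5 is set by the substrate: the half-chair lactone with the C7 aryl group pseudo-equatorial is attacked axially on the face anti to that group, as is usual for 6-substituted dihydropyranones, which gives the 5,7-trans adduct. Neither bromide is reduced under these conditions.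

Step 10
Reactants: 17 (4R,6S)-6-Ar-4-(5-bromo-2-methylpentan-2-yl)oxan-2-one
Product: 19 (3S,4aR,8aRS)-3-Ar-5,5-dimethyl-3,4,4a,5,6,7,8,8a-octahydro-1H-isochromen-1-one (ring A-fused lactone; either C10 epimer), via potassium enolate 18 (not isolated)
Conditions: KN(SiMe3)2, THF, −78 → −20 °C
Reagents that add atoms: none
Why: Intramolecular C-alkylation of a lactone enolate by a primary bromide (6-exo-tet) closes ring A by forming C1–C10. The C10 configuration is immaterial because step 11 erases it, and the aryl bromide is inert to the amide base because C9 has no ortho hydrogen from which an aryne could form.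

Step 11
Reactants: 19 (3S,4aR,8aRS)-3-Ar-5,5-dimethyl-3,4,4a,5,6,7,8,8a-octahydro-1H-isochromen-1-one
Product: 21 (4aR,9S,10aS)-7-[(2S)-1-(benzyloxy)propan-2-yl]-5,6-dimethoxy-1,1-dimethyl-2,3,4,9,10,10a-hexahydro-1H-9,4a-(epoxymethano)phenanthren-12-one (carnosol dimethyl ether 16-benzyl ether), via lithium enolate 20 (not isolated)
Conditions: LiN(C6H11)2 (1.5 equiv), Pd2(dba)3 (5 mol %), P(t-Bu)3 (12 mol %), toluene (0.01 M), 25 → 60 °C
Reagents that add atoms: none
Why: LiN(C6H11)2, chosen because it fully deprotonates a tertiary α-C–H, converts either C10 epimer of 19 into the planar enolate 20, while zerovalent palladium bearing one P(t-Bu)3 inserts into the C9–Br bond; the enolate displaces bromide to give a C10-bound arylpalladium enolate in which the metal spans C9 and C10 in a bridged seven-membered palladacycle, and reductive elimination from divalent palladium forms C9–C10 and returns the catalyst. The closest known reaction type is the palladium-catalysed intramolecular α-arylation of α,α-disubstituted ester and lactone enolates to benzylic quaternary carbons, together with the bridging closures known for ketone enolates. Ring B (C5–C6–C7–C8–C9–C10) closes as the two-carbon arene bridge of a 2-oxabicyclo[2.2.2]octan-3-one; the closure is exo with respect to the C10=C20 enolate bond and passes through a boat of the lactone with C7 raised. C10 is the only new stereocentre and is fixed by C7 through the tether: the aryl group can reach only the enolate face on which it stands, and because ring A fusion places H5 axial on that same face (aryl trans to C5–C4), the trans A/B (4aR,10aS) isomer must result. The step needs C- over O-arylation (the O-bound path would create a bridgehead ketene acetal), reductive elimination over β-hydride loss toward C1 or C5 (favoured by the bulky, electron-rich phosphine) and intramolecular over intermolecular coupling (favoured by the tether and by dilution). The di-ortho-substituted bromide is of the hindered kind that this ligand is known to activate.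

Step 12
Reactants: 21 carnosol dimethyl ether 16-benzyl ether
Product: 22 (4aR,9S,10aS)-5,6-dihydroxy-7-[(2S)-1-hydroxypropan-2-yl]-1,1-dimethyl-2,3,4,9,10,10a-hexahydro-1H-9,4a-(epoxymethano)phenanthren-12-one (16-hydroxycarnosol)
Conditions: BBr3, C6HMe5, CH2Cl2, −78 → 0 °C; then H2O (degassed)
Reagents that add atoms: none
Why: Boron tribromide cleaves the two aryl methyl ethers and the benzyl ether by bromide attack on the O-alkyl carbon of the boron-complexed ethers, and aqueous work-up hydrolyses the borates; pentamethylbenzene traps the benzyl cation before it can alkylate C14. Should the C7–O bond ionise reversibly, re-closure regenerates the same lactone.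

Step 13
Reactants: 22 16-hydroxycarnosol
Product: 23 [(2S)-2-[(4aR,9S,10aS)-5,6-dihydroxy-1,1-dimethyl-12-oxo-2,3,4,9,10,10a-hexahydro-1H-9,4a-(epoxymethano)phenanthren-7-yl]propyl] acetate (16-acetoxycarnosol)
Conditions: immobilised Candida antarctica lipase B, vinyl acetate, t-BuOMe/THF, 35 °C, argon
Reagents that add atoms: vinyl acetate, CC(=O)OC=C
Why: Lipase-catalysed transesterification with an enol ester acylates primary aliphatic alcohols and leaves hindered phenols untouched; the neutral conditions avoid acyl migration and catechol oxidation, and tautomerisation of the released enol makes the transfer irreversible.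

## Compound list

1 | 5-bromo-3,4-dimethoxybenzaldehyde | COc1cc(C=O)cc(Br)c1OC | starting material
2 | 1-bromo-5-(dimethoxymethyl)-2,3-dimethoxybenzene | COc1cc(C(OC)OC)cc(Br)c1OC | intermediate
3 | isopropenylboronic acid pinacol ester | CC(=C)B1OC(C)(C)C(C)(C)O1 | starting material
4 | 5-(dimethoxymethyl)-1,2-dimethoxy-3-(prop-1-en-2-yl)benzene | COc1cc(C(OC)OC)cc(C(C)=C)c1OC | intermediate
5 | 2-{(2R)-2-[5-(dimethoxymethyl)-2,3-dimethoxyphenyl]propyl}-4,4,5,5-tetramethyl-1,3,2-dioxaborolane (not isolated) | COc1cc(C(OC)OC)cc([C@H](C)CB2OC(C)(C)C(C)(C)O2)c1OC | intermediate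
6 | (2S)-2-[5-(dimethoxymethyl)-2,3-dimethoxyphenyl]propan-1-ol | COc1cc(C(OC)OC)cc([C@H](C)CO)c1OC | intermediate
7 | 1-[(2S)-1-(benzyloxy)propan-2-yl]-5-(dimethoxymethyl)-2,3-dimethoxybenzene | COc1cc(C(OC)OC)cc([C@H](C)COCc2ccccc2)c1OC | intermediate
8 | {4-[(2S)-1-(benzyloxy)propan-2-yl]-6-(dimethoxymethyl)-2,3-dimethoxyphenyl}lithium (not isolated) | [Li]c1c(C(OC)OC)cc([C@H](C)COCc2ccccc2)c(OC)c1OC | intermediate
9 | 1-[(2S)-1-(benzyloxy)propan-2-yl]-4-bromo-5-(dimethoxymethyl)-2,3-dimethoxybenzene (not isolated) | Brc1c(C(OC)OC)cc([C@H](C)COCc2ccccc2)c(OC)c1OC | intermediate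
10 | 5-[(2S)-1-(benzyloxy)propan-2-yl]-2-bromo-3,4-dimethoxybenzaldehyde | O=Cc1cc([C@H](C)COCc2ccccc2)c(OC)c(OC)c1Br | intermediate
11 | (1S)-1-Ar-but-3-en-1-yl diisopinocampheylborinate, Ipc from (+)-α-pinene (not isolated) | C=CC[C@H](OB([C@@H]2C[C@@H]3C[C@H]([C@H]2C)C3(C)C)[C@@H]2C[C@@H]3C[C@H]([C@H]2C)C3(C)C)c1cc([C@H](C)COCc2ccccc2)c(OC)c(OC)c1Br | intermediate
12 | (1S)-1-{5-[(2S)-1-(benzyloxy)propan-2-yl]-2-bromo-3,4-dimethoxyphenyl}but-3-en-1-ol | C=CC[C@H](O)c1cc([C@H](C)COCc2ccccc2)c(OC)c(OC)c1Br | intermediate
13 | acryloyl chloride | C=CC(=O)Cl | starting material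
14 | (1S)-1-{5-[(2S)-1-(benzyloxy)propan-2-yl]-2-bromo-3,4-dimethoxyphenyl}but-3-en-1-yl prop-2-enoate | C=CC[C@H](OC(=O)C=C)c1cc([C@H](C)COCc2ccccc2)c(OC)c(OC)c1Br | intermediate
15 | (6S)-6-{5-[(2S)-1-(benzyloxy)propan-2-yl]-2-bromo-3,4-dimethoxyphenyl}-5,6-dihydro-2H-pyran-2-one | O=C1C=CC[C@@H](c2cc([C@H](C)COCc3ccccc3)c(OC)c(OC)c2Br)O1 | intermediate
16 | 5-bromo-2-methylpent-2-ene | CC(C)=CCCBr | starting material
17 | (4R,6S)-6-{5-[(2S)-1-(benzyloxy)propan-2-yl]-2-bromo-3,4-dimethoxyphenyl}-4-(5-bromo-2-methylpentan-2-yl)oxan-2-one | O=C1C[C@H](C(C)(C)CCCBr)C[C@@H](c2cc([C@H](C)COCc3ccccc3)c(OC)c(OC)c2Br)O1 | intermediate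
18 | potassium enolate of 17 (not isolated) | [K+].[O-]C1=C[C@H](C(C)(C)CCCBr)C[C@@H](c2cc([C@H](C)COCc3ccccc3)c(OC)c(OC)c2Br)O1 | intermediate
19 | (3S,4aR,8aRS)-3-{5-[(2S)-1-(benzyloxy)propan-2-yl]-2-bromo-3,4-dimethoxyphenyl}-5,5-dimethyl-3,4,4a,5,6,7,8,8a-octahydro-1H-isochromen-1-one | O=C1O[C@H](c2cc([C@H](C)COCc3ccccc3)c(OC)c(OC)c2Br)C[C@H]2C(C)(C)CCCC12 | intermediate
20 | lithium enolate of 19 (not isolated) | [Li+].[O-]C1=C2CCCC(C)(C)[C@@H]2C[C@@H](c3cc([C@H](C)COCc4ccccc4)c(OC)c(OC)c3Br)O1 | intermediate
21 | carnosol dimethyl ether 16-benzyl ether, (4aR,9S,10aS)-7-[(2S)-1-(benzyloxy)propan-2-yl]-5,6-dimethoxy-1,1-dimethyl-2,3,4,9,10,10a-hexahydro-1H-9,4a-(epoxymethano)phenanthren-12-one | c1ccccc1COC[C@@H](C)c1cc2c(c(OC)c1OC)[C@@]13CCCC(C)(C)[C@@H]1C[C@@H]2OC3=O | intermediate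
22 | 16-hydroxycarnosol, (4aR,9S,10aS)-5,6-dihydroxy-7-[(2S)-1-hydroxypropan-2-yl]-1,1-dimethyl-2,3,4,9,10,10a-hexahydro-1H-9,4a-(epoxymethano)phenanthren-12-one | OC[C@@H](C)c1cc2c(c(O)c1O)[C@@]13CCCC(C)(C)[C@@H]1C[C@@H]2OC3=O | intermediate
23 | 16-acetoxycarnosol (CNP0105472.1) | CC(=O)OC[C@@H](C)c1cc2c(c(O)c1O)[C@@]13CCCC(C)(C)[C@@H]1C[C@@H]2OC3=O | target

## Step count and least certain steps

Total: 13 steps. Longest linear sequence: 13 steps, from 1; compounds 3, 13 and 16 are bought.

Step 11 (key step). The arylpalladium enolate may not reach the boat geometry that reductive elimination requires. The aryl–palladium bond would then be lost by protodebromination, the C-bound enolate could lose a β-hydride toward C1 or C5, or the enolate could condense with unreacted lactone. The fallback drops the organometallic pathway for a photostimulated radical-chain substitution (SRN1). It sets out from 19: enolate 20 is generated with LiN(C6H11)2 in THF/liquid NH3 and irradiated with near-UV light. Electron transfer to the C9–Br bond releases the C9 aryl radical, which adds 6-exo to C10 of the enolate, and the resulting radical anion passes its electron on. The route is rejoined at 21 with no new isolated compound. Intramolecular arylations of this type are known for ketone and amide enolates leading to quaternary benzylic carbons.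

Step 9. Hydrogen-atom transfer and addition of the hindered tertiary radical to a β-substituted lactone may be slower than simple reduction of the radical, so that 15 is recovered. Face selectivity may also suffer at 60 °C if the aryl group does not stay pseudo-equatorial. The fallback generates the radical by reductive decarboxylation at or below room temperature. It sets out from 15: 1,3-dioxoisoindolin-2-yl 5-chloro-2,2-dimethylpentanoate F1 (from commercial 5-chloro-2,2-dimethylpentanoic acid, N-hydroxyphthalimide and a carbodiimide) is irradiated with blue light together with 15, Ru(bpy)3(PF6)2, Hantzsch ester and i-Pr2NEt. This should give the chloroalkyl lactone (4R,6S)-6-Ar-4-(5-chloro-2-methylpentan-2-yl)oxan-2-one F2. KN(SiMe3)2 with NaI then closes ring A, and the route is rejoined at 19.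

Step 3. The ortho methoxy group twists the alkene out of the arene plane and may erode the enantioselectivity. Because C15 is remote, the minor enantiomer would surface later as a diastereomer that is hard to remove. The fallback is an auxiliary-controlled α-arylation that sets out from 2. Coupling of 2 with the trimethylsilyl enolate of (4S)-4-benzyl-3-propanoyl-1,3-oxazolidin-2-one F3 (Pd(dba)2, P(t-Bu)3, ZnF2, DMF, 80 °C) should give (4S)-4-benzyl-3-{(2S)-2-[5-(dimethoxymethyl)-2,3-dimethoxyphenyl]propanoyl}-1,3-oxazolidin-2-one F4, whose diastereomers can be separated by chromatography. LiBH4 reduction rejoins the route at 6. The (4S) auxiliary is expected to give the (2S) centre in this arylation; if the sense proves opposite, the (4R) auxiliary is used.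

Step 5. n-BuLi may deprotonate the benzylic O–CH2 group of the ether, followed by Wittig rearrangement, in competition with a slow ring lithiation. The fallback carries the alcohol through the metalation as a silyl ether and sets out from 6. i-Pr3SiCl/imidazole gives (2S)-2-[5-(dimethoxymethyl)-2,3-dimethoxyphenyl]propyl triisopropylsilyl ether F5. The lithiation, bromination and hydrolysis of step 5 then give 2-bromo-3,4-dimethoxy-5-[(2S)-1-(triisopropylsilyloxy)propan-2-yl]benzaldehyde F6. n-Bu4NF gives 2-bromo-5-[(2S)-1-hydroxypropan-2-yl]-3,4-dimethoxybenzaldehyde F7. Acid-catalysed benzylation with benzyl 2,2,2-trichloroacetimidate (TfOH cat.), which tolerates the aldehyde, rejoins the route at 10.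

Step 12. The boron halide may ionise the C7–O bond, with loss of a proton from C6 or capture of bromide, and the primary borate may go on to the bromide on warming. The fallback opens the lactone on purpose, demethylates the robust acid and re-closes by oxidation. It sets out from 21. Hydrogenolysis (H2, Pd/C, AcOH) cleaves the benzyl ether and the benzylic C7–O bond to give 16-hydroxy-11,12-di-O-methylcarnosic acid F8. BBr3 then gives 16-hydroxycarnosic acid F9. Mild oxidation (O2 in MeOH, or Ag2O) of the catechol and tautomerisation make C7 electrophilic, the C20 carboxylate captures it, and the route is rejoined at 22. This mirrors the known oxidative conversion of carnosic acid into carnosol.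

Step 13. Acyl transfer may be slow because the β-branch carries a very bulky aryl group and may have the configuration the enzyme disfavours. Long reaction times invite phenol acylation and catechol oxidation. The fallback sets out from 22. Exhaustive acetylation (Ac2O, pyridine, DMAP) gives 11,12,16-tri-O-acetyl-16-hydroxycarnosol F10. Selective aminolysis of the two aryl acetates with pyrrolidine at 0 °C, which are far more reactive than the alkyl acetate and the hindered lactone, rejoins the route at 23.

## Further compounds

F0 | step 11 | none | none
F1 | step 9 | 1,3-dioxoisoindolin-2-yl 5-chloro-2,2-dimethylpentanoate | O=C(ON1C(=O)c2ccccc2C1=O)C(C)(C)CCCCl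
F2 | step 9 | (4R,6S)-6-{5-[(2S)-1-(benzyloxy)propan-2-yl]-2-bromo-3,4-dimethoxyphenyl}-4-(5-chloro-2-methylpentan-2-yl)oxan-2-one | O=C1C[C@H](C(C)(C)CCCCl)C[C@@H](c2cc([C@H](C)COCc3ccccc3)c(OC)c(OC)c2Br)O1
F3 | step 3 | (Z)-trimethylsilyl enolate of (4S)-4-benzyl-3-propanoyl-1,3-oxazolidin-2-one | C/C=C(\O[Si](C)(C)C)N1[C@@H](Cc2ccccc2)COC1=O
F4 | step 3 | (4S)-4-benzyl-3-{(2S)-2-[5-(dimethoxymethyl)-2,3-dimethoxyphenyl]propanoyl}-1,3-oxazolidin-2-one | COc1cc(C(OC)OC)cc([C@H](C)C(=O)N2[C@@H](Cc3ccccc3)COC2=O)c1OC
F5 | step 5 | (2S)-2-[5-(dimethoxymethyl)-2,3-dimethoxyphenyl]propyl triisopropylsilyl ether | COc1cc(C(OC)OC)cc([C@H](C)CO[Si](C(C)C)(C(C)C)C(C)C)c1OC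
F6 | step 5 | 2-bromo-3,4-dimethoxy-5-[(2S)-1-(triisopropylsilyloxy)propan-2-yl]benzaldehyde | O=Cc1cc([C@H](C)CO[Si](C(C)C)(C(C)C)C(C)C)c(OC)c(OC)c1Br
F7 | step 5 | 2-bromo-5-[(2S)-1-hydroxypropan-2-yl]-3,4-dimethoxybenzaldehyde | O=Cc1cc([C@H](C)CO)c(OC)c(OC)c1Br
F8 | step 12 | 16-hydroxy-11,12-di-O-methylcarnosic acid | OC[C@@H](C)c1cc2c(c(OC)c1OC)[C@@]1(C(=O)O)CCCC(C)(C)[C@@H]1CC2
F9 | step 12 | 16-hydroxycarnosic acid | OC[C@@H](C)c1cc2c(c(O)c1O)[C@@]1(C(=O)O)CCCC(C)(C)[C@@H]1CC2
F10 | step 13 | 11,12,16-tri-O-acetyl-16-hydroxycarnosol | CC(=O)OC[C@@H](C)c1cc2c(c(OC(C)=O)c1OC(C)=O)[C@@]13CCCC(C)(C)[C@@H]1C[C@@H]2OC3=O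
A1 | alternative 1 | tricyclic C7 ketone with ring C as silyl enol ether (cycloadduct) | COC(=O)[C@]12CCCC(C)(C)[C@@H]1CC(=O)[C@H]1CC([C@H](C)COCc3ccccc3)=C(O[Si](C)(C)C(C)(C)C)C[C@H]12
A2 | alternative 1 | trans-decalin enone ester (C7 ketone, C8=C9 alkene, methyl ester on C10) | COC(=O)[C@]12CCCC(C)(C)[C@@H]1CC(=O)C=C2
A3 | alternative 1 | (S)-configured 2-(tert-butyldimethylsilyloxy)-3-[1-(benzyloxy)propan-2-yl]buta-1,3-diene | C=C(O[Si](C)(C)C(C)(C)C)C(=C)[C@H](C)COCc1ccccc1
A4 | alternative 2 | trans-1-butenyl-2-isopropenyl-1,2-dihydronaphthalene oxazoline | c1ccccc1COC[C@@H](C)c1cc2c(c(OC)c1OC)[C@](CCC=C)(C3=N[C@H](C(C)(C)C)CO3)[C@H](C(C)=C)C=C2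
A5 | alternative 2 | chiral 1-naphthyl oxazoline (7,8-dimethoxy, 6-side chain) | COc1c(OC)c([C@H](C)COCc2ccccc2)cc2cccc(C3=N[C@H](C(C)(C)C)CO3)c12
A6 | alternative 3 | 3-silyloxy carnosol dimethyl ether 16-acetate | CC(=O)OC[C@@H](C)c1cc2c(c(OC)c1OC)[C@@]13CC[C@H](O[Si](C)(C)C(C)(C)C)C(C)(C)[C@@H]1C[C@@H]2OC3=O
A7 | alternative 3 | o-formyl arylacetic acid with silyloxy-substituted vinyl tether | CC(=O)OC[C@@H](C)c1cc(C=O)c(c(OC)c1OC)C(C(=O)O)CC[C@H](O[Si](C)(C)C(C)(C)C)C(C)(C)C=C
A8 | alternative 3 | transient 2-benzopyran-3-one | O=C1OC=C2C=C([C@H](C)COC(C)=O)C(OC)=C(OC)C2=C1CC[C@H](O[Si](C)(C)C(C)(C)C)C(C)(C)C=C
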